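**Plan**

- Retrosynthesis (germacrane numbering): remove the C9 acetate, then cut C9–C10 (aldol), which opens the ten-membered carbocycle and the oxygen-bridged bicycle to a monocyclic 2-methyl-3(2H)-furanone carrying a C9 aldehyde; then cut O–C3 and C3–C4 of the furanone (ynone cyclisation, Sonogashira), the C8–O ester (with inversion), C7–C8 (Barbier), and the butenolide C7=C11 (metathesis) with its ester C–O.
- Forward: acrolein and a propynyl Grignard reagent give a resolved dienyl iodide; metathesis closes the butenolide; the Barbier step turns it into the α-methylene-γ-lactone; Mitsunobu esterification, alkyne coupling and gold closure of the furanone follow; the aldol closes the bridged macrocycle; acetylation ends the route.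
- Enabling feature: C10 is both the α-carbon of the C1 ketone and the sp3 O–C carbon of the furanone ring (O, C3, C2, C1, C10). Enolisation therefore gives an aromatic 3-silyloxyfuran that is nucleophilic at C10, and the (Z)-C4=C5 alkene with the trans-fused lactone (C6, C7, C11, C12, O) holds C9 over it.
- Stereochemistry: C6 comes from a catalytic Sharpless kinetic resolution; C7 and C8 are relayed from C6 in the Barbier step (C8 is then inverted in the Mitsunobu step); C9 and C10 are set together in the aldol by the C6–C8 array; the (Z)-alkene comes from trans-hydroalumination and iodination.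

Key step: step 15

Remark (numbering): germacrane numbering of the target is used for all intermediates: C1 ketone, C2=C3 enol ether, C4=C5, C6 lactone carbinol, C7, C8 (3-methylbutanoate), C9 (acetate), C10 (quaternary), C11=C13 methylene, C12 lactone carbonyl, C14 and C15 methyls.

Remark (chemistry): the zinc Barbier reaction of step 6 is assumed to pass through the closed chair transition state. The lactate-derived centre (future C10) and the propargylic carbinol of 16 and 17 are erased later, so their configuration is immaterial.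

**Route**

Step 1
Reactants: 1 acrolein + 2 prop-1-yn-1-ylmagnesium bromide (CH3C≡CMgBr)
Product: 3 rac-hex-1-en-4-yn-3-ol
Conditions: THF, −78 °C to 0 °C; aq. NH4Cl
Reagents that add atoms: none
Why: 1,2-addition of the hard alkynyl Grignard reagent to the enal carbonyl should give the racemic vinyl propynyl carbinol.

Step 2
Reactants: 3 rac-hex-1-en-4-yn-3-ol
Product: 4 (3S)-hex-1-en-4-yn-3-ol
Conditions: Ti(OiPr)4 (10 mol %), L-(+)-diisopropyl tartrate (12 mol %), t-BuOOH (0.6 equiv), 4 Å molecular sieves, CH2Cl2, −20 °C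
Reagents that add atoms: none
Why: Sharpless kinetic resolution; with the L-(+)-tartrate the (R)-alcohol should be epoxidised at its vinyl group much faster, so the (S)-alcohol is recovered, and this catalytic step sets C6.

Step 3
Reactants: 4 (3S)-hex-1-en-4-yn-3-ol
Product: 5 (3S,4Z)-5-iodohexa-1,4-dien-3-ol
Conditions: NaAlH2(OCH2CH2OMe)2, THF, 0 °C to rt; then I2, −78 °C
Reagents that add atoms: iodine, II
Why: alkoxide-directed trans-hydroalumination of the propargylic alcohol places aluminium on the distal alkyne carbon cis to the carbinol carbon, and iodinolysis with retention should give the (Z)-vinyl iodide that fixes the C4=C5 geometry.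

Step 4
Reactants: 5 (3S,4Z)-5-iodohexa-1,4-dien-3-ol + 6 2-(bromomethyl)prop-2-enoic acid
Product: 7 (3S,4Z)-5-iodohexa-1,4-dien-3-yl 2-(bromomethyl)prop-2-enoate
Conditions: DCC, DMAP (5 mol %), CH2Cl2, −10 °C to 0 °C
Reagents that add atoms: none
Why: Steglich esterification of the secondary allylic alcohol; low temperature and little DMAP should leave the allylic bromide untouched, and C6 is not involved.

Step 5
Reactants: 7 (3S,4Z)-5-iodohexa-1,4-dien-3-yl 2-(bromomethyl)prop-2-enoate
Product: 8 (5S)-3-(bromomethyl)-5-[(1Z)-2-iodoprop-1-en-1-yl]furan-2(5H)-one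
Conditions: second-generation Grubbs catalyst RuCl2(=CHPh)(H2IMes)(PCy3) (5 mol %), 1,4-benzoquinone (10 mol %), toluene (0.01 M), 80 °C
Reagents that add atoms: none
Why: ring-closing metathesis of the vinyl group with the 2-substituted acrylate should close the five-membered butenolide (C7=C11) with loss of ethene; the vinyl iodide is inert to the ruthenium carbene and benzoquinone suppresses double-bond migration at C6.

Step 6
Reactants: 8 (5S)-3-(bromomethyl)-5-[(1Z)-2-iodoprop-1-en-1-yl]furan-2(5H)-one + 9 {[tert-butyl(dimethyl)silyl]oxy}acetaldehyde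
Product: 10 (4R,5S)-4-[(1R)-2-{[tert-butyl(dimethyl)silyl]oxy}-1-hydroxyethyl]-5-[(1Z)-2-iodoprop-1-en-1-yl]-3-methylideneoxolan-2-one
Conditions: Zn dust, THF–sat. aq. NH4Cl, 0 °C to rt
Reagents that add atoms: none
Why: Barbier allylation; the allylzinc should attack the aldehyde through its γ-carbon C7 in a chair-like six-membered transition state, anti to the C6 substituent (trans-lactone, C7) and with anti simple diastereoselection because the ring fixes C6 trans to the CH2Zn carbon (C8 = R, the epimer that step 7 inverts), creating the exocyclic methylene at the same time.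

Step 7
Reactants: 10 (4R,5S)-4-[(1R)-2-{[tert-butyl(dimethyl)silyl]oxy}-1-hydroxyethyl]-5-[(1Z)-2-iodoprop-1-en-1-yl]-3-methylideneoxolan-2-one
Product: 11 (1S)-2-{[tert-butyl(dimethyl)silyl]oxy}-1-{(2S,3S)-2-[(1Z)-2-iodoprop-1-en-1-yl]-4-methylidene-5-oxooxolan-3-yl}ethyl 3-methylbutanoate
Conditions: PPh3, DIAD, 3-methylbutanoic acid, toluene, 0 °C to rt (betaine preformed)
Reagents that add atoms: 3-methylbutanoic acid, CC(C)CC(=O)O
Why: Mitsunobu esterification; SN2 displacement of the alkoxyphosphonium by the carboxylate should invert C8 to the required S configuration and install the ester in one operation.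

Step 8
Reactants: 12 ethyl (2S)-2-hydroxypropanoate
Product: 13 ethyl (2S)-2-{[tert-butyl(dimethyl)silyl]oxy}propanoate
Conditions: TBSCl, imidazole, CH2Cl2, rt
Reagents that add atoms: tert-butyl(chloro)dimethylsilane, CC(C)(C)[Si](C)(C)Cl
Why: routine silylation of the secondary alcohol.

Step 9
Reactants: 13 ethyl (2S)-2-{[tert-butyl(dimethyl)silyl]oxy}propanoate + 14 ethynylmagnesium bromide (HC≡CMgBr)
Product: 16 (4S)-4-{[tert-butyl(dimethyl)silyl]oxy}pent-1-yn-3-ol (both C3 epimers), via aldehyde 15 (not isolated)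
Conditions: i-Bu2AlH (1.05 equiv), CH2Cl2, −78 °C; then HC≡CMgBr, THF, −78 °C to rt
Reagents that add atoms: none
Why: half-reduction of the α-silyloxy ester to the aldehyde at −78 °C and in situ Grignard addition should give the propargylic alcohol; its carbinol configuration is irrelevant because step 11 oxidises it.

Step 10
Reactants: 11 (1S)-2-{[tert-butyl(dimethyl)silyl]oxy}-1-{(2S,3S)-2-[(1Z)-2-iodoprop-1-en-1-yl]-4-methylidene-5-oxooxolan-3-yl}ethyl 3-methylbutanoate + 16 (4S)-4-{[tert-butyl(dimethyl)silyl]oxy}pent-1-yn-3-ol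
Product: 17 (1S)-2-{[tert-butyl(dimethyl)silyl]oxy}-1-{(2R,3S)-2-[(1Z,6S)-6-{[tert-butyl(dimethyl)silyl]oxy}-5-hydroxy-2-methylhept-1-en-3-yn-1-yl]-4-methylidene-5-oxooxolan-3-yl}ethyl 3-methylbutanoate (both carbinol epimers)
Conditions: Pd(PPh3)4 (5 mol %), CuI (10 mol %), Et3N, THF, rt
Reagents that add atoms: none
Why: Sonogashira coupling of the vinyl iodide with the terminal alkyne should form C3–C4 with retention of the (Z)-geometry; the tertiary amine cannot add irreversibly to the methylene lactone.

Step 11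
Reactants: 17 the enynol of step 10
Product: 18 (1S)-2-{[tert-butyl(dimethyl)silyl]oxy}-1-{(2R,3S)-2-[(1Z,6S)-6-{[tert-butyl(dimethyl)silyl]oxy}-2-methyl-5-oxohept-1-en-3-yn-1-yl]-4-methylidene-5-oxooxolan-3-yl}ethyl 3-methylbutanoate
Conditions: MnO2 (excess), CH2Cl2, rt
Reagents that add atoms: none
Why: MnO2 oxidation of the propargylic alcohol, the only free hydroxyl, should give the ynone and merge the two carbinol epimers.

Step 12
Reactants: 18 the bis-silyl ynone of step 11
Product: 19 (1S)-2-hydroxy-1-{(2R,3S)-2-[(1Z,6S)-6-hydroxy-2-methyl-5-oxohept-1-en-3-yn-1-yl]-4-methylidene-5-oxooxolan-3-yl}ethyl 3-methylbutanoate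
Conditions: HF·pyridine, pyridine, THF, 0 °C to rt
Reagents that add atoms: none
Why: buffered HF should cleave both silyl ethers; the non-basic medium is chosen to avoid migration of the C8 ester to the freed C9 hydroxyl.

Step 13
Reactants: 19 the γ-hydroxy ynone diol of step 12
Product: 20 (1S)-2-hydroxy-1-{(2R,3S)-2-[(1Z)-2-[(5S)-5-methyl-4-oxo-4,5-dihydrofuran-2-yl]prop-1-en-1-yl]-4-methylidene-5-oxooxolan-3-yl}ethyl 3-methylbutanoate
Conditions: (Ph3P)AuNTf2 (3 mol %), CH2Cl2, rt
Reagents that add atoms: none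
Why: gold-catalysed 5-endo-dig cycloisomerisation of the γ-hydroxy ynone (O10 onto the activated alkyne carbon C3) should give the 3(2H)-furanone; the remote primary alcohol cannot compete.

Step 14
Reactants: 20 the furanone alcohol of step 13
Product: 21 (1S)-1-{(2R,3S)-2-[(1Z)-2-[(5S)-5-methyl-4-oxo-4,5-dihydrofuran-2-yl]prop-1-en-1-yl]-4-methylidene-5-oxooxolan-3-yl}-2-oxoethyl 3-methylbutanoate
Conditions: Dess–Martin periodinane, NaHCO3, CH2Cl2, 0 °C
Reagents that add atoms: none
Why: buffered Dess–Martin oxidation of the primary alcohol should give the α-acyloxy aldehyde without epimerising C8; the product is used directly.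

Step 15
Reactants: 21 the furanone aldehyde of step 14
Product: 24 (4Z,6R,7S,8S,9R,10R)-9-hydroxy-8-(3-methylbutanoyloxy)-1-oxo-3,10-epoxygermacra-2,4,11(13)-trien-12,6-olide, via silyloxyfuran 22 (not isolated), via silyl ether 23 (not isolated)
Conditions: i-Pr2NEt (1.1 equiv), Me3SiOTf (1.1 equiv), CH2Cl2 (1 mM), −78 °C; then Me3SiOTf (0.3 equiv), −78 to −40 °C; aq. citric acid, THF
Reagents that add atoms: none
Why: The amine and silyl triflate should enolise only the furanone, because its enol is an aromatic furan, to give the 2-methyl-3-(trimethylsilyloxy)furan 22; silyl activation of the C9 aldehyde then triggers an intramolecular Mukaiyama aldol addition of furan C10 to C9 with silyl transfer to the new alkoxide, which gives 23 and blocks the retro-aldol return to the aromatic furan. The closest known reaction type is the intermolecular Mukaiyama aldol of 2-alkyl-3-silyloxyfurans with aldehydes at C2, together with ring-closing Mukaiyama aldols used for medium rings. The new bond closes the ten-membered carbocycle C1–C10 (10-exo-trig at the aldehyde with the enol double bond C1=C10 inside the ring; nine-membered when counted through the furan oxygen) and with it the whole 11-oxabicyclo[6.2.1]undecane, whose oxygen bridge and two-carbon bridge C1–C2 are already present as the planar furan. C10: the chain C4–C9 can reach C10 only by folding across the furan oxygen, and with the trans-fused lactone and the (Z)-alkene the fold that turns H7 and H8 toward the furan and the lactone ring and the C8 ester outward is expected to be the unstrained one, which presents the Re face of C10 (10R). C9: in that fold the silyl-activated carbonyl oxygen points away from the furan and H9 under it, so the Si face of the aldehyde should be attacked (9R, 8,9-syn). The step needs chemoselectivity for the aldehyde over the methylene lactone (secured by the much higher electrophilicity of the activated aldehyde), closure over oligomerisation (high dilution plus preorganisation by furan, (Z)-alkene and lactone) and retention of C8 (the single equivalent of base is consumed by the far more acidic furanone at −78 °C).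

Step 16
Reactants: 24 the C9 alcohol of step 15
Product: 25 (4Z,6R,7S,8S,9R,10R)-9-acetoxy-8-(3-methylbutanoyloxy)-1-oxo-3,10-epoxygermacra-2,4,11(13)-trien-12,6-olide (CNP0255553.1)
Conditions: Ac2O, pyridine, DMAP (cat.), CH2Cl2, 0 °C
Reagents that add atoms: acetic anhydride, CC(=O)OC(C)=O
Why: DMAP-catalysed acetylation of the hindered secondary C9 hydroxyl with retention; mild base and low temperature are chosen to avoid retro-aldol cleavage of the β-hydroxy ketone.

**Compound list**

1 | acrolein (prop-2-enal) | C=CC=O | starting material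
2 | prop-1-yn-1-ylmagnesium bromide | CC#C[Mg]Br | starting material
3 | rac-hex-1-en-4-yn-3-ol | C=CC(O)C#CC | intermediate
4 | (3S)-hex-1-en-4-yn-3-ol | C=C[C@H](O)C#CC | intermediate
5 | (3S,4Z)-5-iodohexa-1,4-dien-3-ol | C=C[C@H](O)/C=C(/C)I | intermediate
6 | 2-(bromomethyl)prop-2-enoic acid | C=C(CBr)C(=O)O | starting material
7 | (3S,4Z)-5-iodohexa-1,4-dien-3-yl 2-(bromomethyl)prop-2-enoate | C=C(CBr)C(=O)O[C@@H](C=C)/C=C(/C)I | intermediate
8 | (5S)-3-(bromomethyl)-5-[(1Z)-2-iodoprop-1-en-1-yl]furan-2(5H)-one | BrCC1=C[C@@H](/C=C(/C)I)OC1=O | intermediate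
9 | {[tert-butyl(dimethyl)silyl]oxy}acetaldehyde | O=CCO[Si](C)(C)C(C)(C)C | starting material
10 | (4R,5S)-4-[(1R)-2-{[tert-butyl(dimethyl)silyl]oxy}-1-hydroxyethyl]-5-[(1Z)-2-iodoprop-1-en-1-yl]-3-methylideneoxolan-2-one | C=C1C(=O)O[C@H](/C=C(/C)I)[C@H]1[C@@H](O)CO[Si](C)(C)C(C)(C)C | intermediate
11 | (1S)-2-{[tert-butyl(dimethyl)silyl]oxy}-1-{(2S,3S)-2-[(1Z)-2-iodoprop-1-en-1-yl]-4-methylidene-5-oxooxolan-3-yl}ethyl 3-methylbutanoate | C=C1C(=O)O[C@H](/C=C(/C)I)[C@H]1[C@H](OC(=O)CC(C)C)CO[Si](C)(C)C(C)(C)C | intermediate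
12 | ethyl (2S)-2-hydroxypropanoate (ethyl L-lactate) | C[C@H](O)C(=O)OCC | starting material
13 | ethyl (2S)-2-{[tert-butyl(dimethyl)silyl]oxy}propanoate | C[C@H](O[Si](C)(C)C(C)(C)C)C(=O)OCC | intermediate
14 | ethynylmagnesium bromide | C#C[Mg]Br | starting material
15 | (2S)-2-{[tert-butyl(dimethyl)silyl]oxy}propanal | C[C@H](O[Si](C)(C)C(C)(C)C)C=O | intermediate
16 | (4S)-4-{[tert-butyl(dimethyl)silyl]oxy}pent-1-yn-3-ol (both C3 epimers) | C#CC(O)[C@H](C)O[Si](C)(C)C(C)(C)C | intermediate
17 | (1S)-2-{[tert-butyl(dimethyl)silyl]oxy}-1-{(2R,3S)-2-[(1Z,6S)-6-{[tert-butyl(dimethyl)silyl]oxy}-5-hydroxy-2-methylhept-1-en-3-yn-1-yl]-4-methylidene-5-oxooxolan-3-yl}ethyl 3-methylbutanoate (both carbinol epimers) | C=C1C(=O)O[C@H](/C=C(/C)C#CC(O)[C@H](C)O[Si](C)(C)C(C)(C)C)[C@H]1[C@H](OC(=O)CC(C)C)CO[Si](C)(C)C(C)(C)C | intermediate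
18 | (1S)-2-{[tert-butyl(dimethyl)silyl]oxy}-1-{(2R,3S)-2-[(1Z,6S)-6-{[tert-butyl(dimethyl)silyl]oxy}-2-methyl-5-oxohept-1-en-3-yn-1-yl]-4-methylidene-5-oxooxolan-3-yl}ethyl 3-methylbutanoate | C=C1C(=O)O[C@H](/C=C(/C)C#CC(=O)[C@H](C)O[Si](C)(C)C(C)(C)C)[C@H]1[C@H](OC(=O)CC(C)C)CO[Si](C)(C)C(C)(C)C | intermediate
19 | (1S)-2-hydroxy-1-{(2R,3S)-2-[(1Z,6S)-6-hydroxy-2-methyl-5-oxohept-1-en-3-yn-1-yl]-4-methylidene-5-oxooxolan-3-yl}ethyl 3-methylbutanoate | C=C1C(=O)O[C@H](/C=C(/C)C#CC(=O)[C@H](C)O)[C@H]1[C@H](OC(=O)CC(C)C)CO | intermediate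
20 | (1S)-2-hydroxy-1-{(2R,3S)-2-[(1Z)-2-[(5S)-5-methyl-4-oxo-4,5-dihydrofuran-2-yl]prop-1-en-1-yl]-4-methylidene-5-oxooxolan-3-yl}ethyl 3-methylbutanoate | C=C1C(=O)O[C@H](/C=C(/C)C2=CC(=O)[C@H](C)O2)[C@H]1[C@H](OC(=O)CC(C)C)CO | intermediate
21 | (1S)-1-{(2R,3S)-2-[(1Z)-2-[(5S)-5-methyl-4-oxo-4,5-dihydrofuran-2-yl]prop-1-en-1-yl]-4-methylidene-5-oxooxolan-3-yl}-2-oxoethyl 3-methylbutanoate | C=C1C(=O)O[C@H](/C=C(/C)C2=CC(=O)[C@H](C)O2)[C@H]1[C@H](OC(=O)CC(C)C)C=O | intermediate
22 | (1S)-1-{(2R,3S)-2-[(1Z)-2-{5-methyl-4-[(trimethylsilyl)oxy]furan-2-yl}prop-1-en-1-yl]-4-methylidene-5-oxooxolan-3-yl}-2-oxoethyl 3-methylbutanoate | C=C1C(=O)O[C@H](/C=C(/C)c2cc(O[Si](C)(C)C)c(C)o2)[C@H]1[C@H](OC(=O)CC(C)C)C=O | intermediate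
23 | (4Z,6R,7S,8S,9R,10R)-8-(3-methylbutanoyloxy)-1-oxo-9-[(trimethylsilyl)oxy]-3,10-epoxygermacra-2,4,11(13)-trien-12,6-olide | C=C1C(=O)O[C@@H]2/C=C(/C)C3=CC(=O)[C@](C)(O3)[C@H](O[Si](C)(C)C)[C@@H](OC(=O)CC(C)C)[C@@H]12 | intermediate
24 | (4Z,6R,7S,8S,9R,10R)-9-hydroxy-8-(3-methylbutanoyloxy)-1-oxo-3,10-epoxygermacra-2,4,11(13)-trien-12,6-olide | C=C1C(=O)O[C@@H]2/C=C(/C)C3=CC(=O)[C@](C)(O3)[C@H](O)[C@@H](OC(=O)CC(C)C)[C@@H]12 | intermediate
25 | (4Z,6R,7S,8S,9R,10R)-9-acetoxy-8-(3-methylbutanoyloxy)-1-oxo-3,10-epoxygermacra-2,4,11(13)-trien-12,6-olide (CNP0255553.1) | C=C1C(=O)O[C@@H]2/C=C(/C)C3=CC(=O)[C@](C)(O3)[C@H](OC(C)=O)[C@@H](OC(=O)CC(C)C)[C@@H]12 | target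

**Step count and risks**

Total steps: 16. Longest linear sequence: 14 (steps 1–7 and 10–16); the alkyne branch is steps 8–9.

Steps most likely to fail:

1. Step 15. The chain may fold onto the wrong face of the furan or present the wrong aldehyde face, or intermolecular aldol oligomerisation may outrun closure. Fallback: from 21, bromination at C10 (N-bromosuccinimide, catalytic NH4OAc, Et2O, 0 °C) would give the 2-bromo-2-methylfuranone aldehyde F1. SmI2 in THF at −78 °C under high dilution would then generate the trivalent samarium enolate at C10, which should add to the C9 aldehyde through a closed, metal-bridged transition state (intramolecular Reformatsky-type aldol, established for medium rings) and return to the route at 24.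

2. Step 7. The activated C8 alcohol may eliminate toward the C7=C8 diene, or esterification may occur with retention through an acyloxyphosphonium path, instead of clean SN2 inversion. Fallback: from 10, Tf2O and pyridine in CH2Cl2 at −30 °C would give the C8 triflate F2; displacement with cesium 3-methylbutanoate (18-crown-6, toluene, rt) should proceed with inversion and return to the route at 11.

3. Step 10. The amine or the copper acetylide may add to the methylene lactone, the vinylpalladium intermediate may cyclise onto it in a Heck-type reaction, or the alkyne may homocouple. Fallback: from 16, heating with Bu3SnOMe (neat, 60 °C) would give the alkynylstannane F3; amine-free and copper-free Stille coupling with 11 (Pd2(dba)3, AsPh3, THF–DMF, rt) should return to the route at 17.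

Further compounds
F1 | step 15 | (1S)-1-{(2R,3S)-2-[(1Z)-2-(5-bromo-5-methyl-4-oxo-4,5-dihydrofuran-2-yl)prop-1-en-1-yl]-4-methylidene-5-oxooxolan-3-yl}-2-oxoethyl 3-methylbutanoate (both bromide epimers) | C=C1C(=O)O[C@H](/C=C(/C)C2=CC(=O)C(C)(Br)O2)[C@H]1[C@H](OC(=O)CC(C)C)C=O
F2 | step 7 | (1R)-2-{[tert-butyl(dimethyl)silyl]oxy}-1-{(2S,3S)-2-[(1Z)-2-iodoprop-1-en-1-yl]-4-methylidene-5-oxooxolan-3-yl}ethyl trifluoromethanesulfonate | C=C1C(=O)O[C@H](/C=C(/C)I)[C@H]1[C@@H](OS(=O)(=O)C(F)(F)F)CO[Si](C)(C)C(C)(C)C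
F3 | step 10 | (4S)-4-{[tert-butyl(dimethyl)silyl]oxy}-1-(tributylstannyl)pent-1-yn-3-ol (both C3 epimers) | CCCC[Sn](CCCC)(CCCC)C#CC(O)[C@H](C)O[Si](C)(C)C(C)(C)C
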